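All runs were computed for an exercise; scatter was added.

Time is what I count in set-up west, where second nucleophile enters over 2.50 h while substrate is already leaving.

| flask | substrate | first nucleophile | second nucleophile | remark | time |
|---|---|---|---|---|---|
| elm | 0.10 M | 0.050 M | 0.105 M | run made earlier |  |
| larch | 0.050 M | 0.050 M | 0.105 M | run made earlier |  |
| cedar | 0.075 M | 0.050 M | 0.105 M | run made earlier |  |
| birch | 0.10 M | 0.025 M | 0.105 M | run made earlier |  |
| south | 0.10 M | 0.0500 M | 0.105 M | one stirred flow tank at steady state, fed with the mixture as stated, mean residence time 5.0 h |  |
| north-east | 0.10 M | 0.0500 M (fed, over 2.50 h) | 0.105 M | a stirred flask in which first nucleophile is dosed at a steady rate over 2.50 h without added volume, worked up at 5.0 h | 5.0 h |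
| north-west | 0.10 M | 0.0500 M | 0.105 M | everything together in a closed stirred flask, run for 5.0 h | 5.0 h |
| west | 0.10 M | 0.0500 M | 0.105 M (fed, over 2.50 h) | all but second nucleophile at the start; second nucleophile goes in evenly over 2.50 h, the run ends at 5.0 h | 5.0 h |

| run | time / h | target / % |
|---|---|---|
| elm | 0.667 | 7.2 |
| elm | 1.33 | 10.4 |
| elm | 2.00 | 11.6 |
| elm | 3.00 | 11.1 |
| elm | 4.00 | 10.1 |
| elm | 5.00 | 10.3 |
| larch | 0.200 | 2.5 |
| larch | 0.667 | 6.3 |
| larch | 1.00 | 7.9 |
| larch | 1.50 | 8.1 |
| larch | 2.50 | 8.4 |
| larch | 3.00 | 8.0 |
| larch | 4.00 | 8.1 |
| cedar | 0.333 | 4.5 |
| cedar | 0.500 | 5.5 |
| cedar | 0.667 | 7.3 |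
| cedar | 1.00 | 8.3 |
| cedar | 1.50 | 9.2 |
| cedar | 2.50 | 9.5 |
| cedar | 4.00 | 8.7 |
| birch | 0.333 | 2.2 |
| birch | 1.00 | 5.0 |
| birch | 2.00 | 7.4 |
| birch | 3.00 | 6.2 |
| birch | 4.00 | 6.1 |

(scatter of a reading: 0.3 percentage points)

- the stated concentrations are those of everything mixed, before any reaction; amounts are the same in each set-up
- the feed brings no volume worth counting
- the earlier runs were made in a closed, stirred flask

- the set-up with the highest amount of target at the outlet or at the end, in percent of the substrate put in ("none" if the first two lie within 2 percentage points) (south / north-east / north-west / west / none)
- amount of target at the outlet or at the end, in percent of the substrate put in, south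
- amount of target at the outlet or at the end, in percent of the substrate put in, north-east
- amount of target at the outlet or at the end, in percent of the substrate put in, north-west
- amount of target at the outlet or at the end, in percent of the substrate put in, west

The birch run has half the first nucleophile of the elm run, yet both read their peak at 2.00 h, so I take substrate to leave on its own first-order clock. In the larch run target reads 6.3% at 0.667 h against a plateau of 8.4%. That gives a rate constant k = 2.08 /h, a half-life of 0.334 h, as a rough reading.

In west the feed brings r = 0.0420 M/h of second nucleophile, while substrate at first leaves at 0.208 M/h, which is faster. The two rates meet at t_c = 0.769 h, after 2.30 half-lives. I call the spill, 47.5%, the substrate gone by t_c less the second nucleophile fed by t_c, per substrate charged. I give the spill to first nucleophile, and it fits, being less than the charge of first nucleophile, though my count takes nearly all of it.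

The spill counts target and whatever target later becomes. The elm run reads 11.6% at 2.00 h and 10.3% at 5.00 h, and scaling by that ratio gives 42.2%. This is my weak link, because by my count spilled target in west ages 4.62 h on average, longer than the elm window of 3.00 h. So I reforge it with the fall per hour read from the elm run, 0.0374 /h, held over that age, and commit to 39.3% for west.

The forecast names west as best, with south 11.3%, north-east 6%, north-west 10.2% and west 17%, and says of west that “second nucleophile stays starved while first nucleophile works on abundant substrate”. My west figure is higher than the forecast's; I reckoned west by itself and take the forecast's figures for the other set-ups.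

The simulation gives west as best, with south 12.5%, north-east 4.57%, north-west 10.3% and west 35.2%.

    first nucleophile + intermediate → target (k = 539 /M/h)
    substrate → intermediate (k = 1.92 /h)
    target ⇌ isomer of the product (K = 0.457, k = 0.106 /h)
    second nucleophile + intermediate → other capture product (k = 2980 /M/h)

At 5.00 h west holds target 35.2% and isomer of the product 11.7%, together 46.9%, beside a spill of 47.5%. The neighbouring flask is north-east with second nucleophile cut to 0.063 M, which is 0.630 equiv. There second nucleophile stands in the flask from the start, so the count has no race with a feed: the substrate beyond that charge makes a spill of 37.0%. That flask ends with second nucleophile at 0%, other capture product 63.0%, isomer of the product 8.22% and target 28.8%.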